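The ratio I watch is y, c(left-handed substrate)/c(right-handed substrate), since the asked excess is that ratio rewritten: one minus y over one plus y.

the same everywhere: left-handed substrate 10 mM; right-handed substrate 10 mM; racemization catalyst 50 µM

| run | partner | free catalyst | remark | time |
|---|---|---|---|---|
| Sunday's | 30 mM | 90 µM | run made earlier |  |
| Wednesday's | 30 mM | 190 µM | run made earlier |  |
| grey | 30.0 mM | 80 µM |  | 6.0 min |
| red | 30.0 mM | 120 µM |  | 6.0 min |

- Sunday's (time / min: right-handed substrate / %, left-handed substrate / %, left-handed product / %): 0.250: 40.1, 32.2, 16.4; 0.417: 36.1, 26.3, 20.0; 0.667: 29.2, 19.9, 24.4; 1.00: 25.7, 15.0, 32.2; 2.00: 15.1, 5.0, 38.8; 3.00: 11.5, 3.0, 43.2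
- Wednesday's (time / min: right-handed substrate / %, left-handed substrate / %, left-handed product / %): 0.200: 35.6, 26.8, 21.0; 0.667: 19.3, 10.0, 37.9; 1.00: 16.6, 6.8, 41.5; 1.50: 10.1, 4.2, 44.9; 2.50: 5.3, 0.6, 47.8; 3.00: 0.3, 0.3, 45.8

(each reading ± 1 percentage point)

- which of the two ends with the higher excess of right-handed substrate over left-handed substrate among what is left of the two ("neither" if they lie within 2 percentage points) (grey / red / neither)
- excess of right-handed substrate over left-handed substrate among what is left of the two at the end, grey
- excess of right-handed substrate over left-handed substrate among what is left of the two at the end, red

- free catalyst is single-handed; left-handed substrate and right-handed substrate are mirror images of each other, charged as a racemate, each of them at the stated concentration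
- an excess is the difference of the two amounts in percent of their sum
- an excess is below zero if the other one leads

I work in powers of ten. Between 0.667 min and 3.00 min, Sunday's run reads 2.03 powers of ten of left-handed substrate lost per power of ten of right-handed substrate lost, the selectivity factor, a rough reading with the left-handed value so small. While no racemization swaps the two forms, y equals the remaining fraction of right-handed substrate raised to s minus one.

Now the settings. By hand, free catalyst and time should act through their product, and the readings agree: Sunday's at 2.00 min and Wednesday's at 1.00 min, with near-equal products, show right-handed substrate at 15.1% and 16.6%. Grey's product matches Wednesday's at 2.50 min, so I take 5.3%, which is 10.6% of its charge, and my excess for grey is 82.0%. Red's product lies beyond Wednesday's last reading, 0.3% with a scatter of 1 percentage point, which I pass over. Continuing the logarithmic fall from 1.50 min to 2.50 min leaves 4.62%, so my excess for red is 91.9%. Grey and red hold partner and racemization catalyst at the charges of both runs, so I turn neither.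

The forecast puts red ahead, with 78% (66% to 85%) for grey and 88% (75% to 95%) for red, below my figures, holding that racemization “may slightly hold the excess down late on”.

The flask gives red ahead, with 87.4% for grey and 94.8% for red.

    partner + free catalyst + right-handed substrate → free catalyst + right-handed product (k = 5020 /M²/s)
    left-handed product ⇌ right-handed product (k = 0.0416 /s)
    partner + free catalyst + left-handed substrate → free catalyst + left-handed product (k = 11700 /M²/s)
    left-handed substrate + racemization catalyst ⇌ right-handed substrate + racemization catalyst, rate k4*[racemization catalyst]*[left-handed substrate] forward; the back reaction follows from the equilibrium constant (k = 1010 /M/s)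
    partner + racemization catalyst → spent catalyst (k = 3.52 /M/s)

Grey's racemization catalyst stands at 0% by 3.00 min. With grey's final 11% of right-handed substrate, s gives 81.3%, under the flask's value.

The neighbour with 7.5 mM of partner keeps 65% of its right-handed substrate, so s gives 21.8%. That flask computes to 1.39%, and it still holds 9.28% racemization catalyst at 6.00 min.

The readings are simulated with made-up constants; the scatter is artificial.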